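**Plan**

- Retrosynthesis: after the phenol is masked as a benzyl ether, the two bonds from lactone C3 to the benzylic carbons of ring A and ring B are cut. This gives two molecules of (S)-4-(3,4-dimethoxybenzyl)butyrolactone 13 and the diaryl ether bis(benzylic bromide) 19. Compound 19 is cut at the aryl C–O bond into vanillin and O-benzyl-5-bromovanillin.
- Enabling feature: in each lactone ring, C4 carries the 3,4-dimethoxybenzyl group and, once C3 is freed, lies between C3H2 and C5H2. It can therefore be built as the α-carbon of a 5-substituted butyrolactone whose carbonyl carbon is later reduced to become C5H2. The C4–benzyl bond is cut there, giving trityl lactone 4 and bromide 6.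
- Forward order: D-glutamic acid gives the template lactone 4, which is benzylated (no ring formed). Reduction, detritylation, periodate cleavage and oxidation re-close the five-membered lactone with the carbonyl transposed (13). The diaryl ether is made by Ullmann coupling and converted to 19. Two enolates of 13 are joined to 19, and hydrogenolysis ends the route.
- Stereochemistry: C2 of D-glutamic acid becomes C5 of 4 and directs the benzyl group trans (1,3-induction), which sets C4 (S) of 13 before the template carbon is excised. C4 of 13 then directs the second benzylation trans (1,2-induction), setting C3 (S) in both lactones.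

Key step: step 5

Remark on the chemistry: the SMILES string is read as trans-(3S,4S) in both lactone rings. Compounds 2 and 3 can also be bought as single enantiomers, but the route is written from D-glutamic acid.

**Route**

Step 1
Reactants: 1 D-glutamic acid
Product: 2 (R)-5-oxotetrahydrofuran-2-carboxylic acid
Conditions: NaNO2, aq. HCl, 0 °C to rt
Reagents that add atoms: none
Why: Nitrous acid deamination of the α-amino acid proceeds with α-carboxylate participation (double inversion), so the γ-carboxyl oxygen closes the lactone with net retention at the (R) carbon.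

Step 2
Reactants: 2 (R)-5-oxotetrahydrofuran-2-carboxylic acid
Product: 3 (R)-5-(hydroxymethyl)dihydrofuran-2(3H)-one
Conditions: BH3·SMe2, THF, 0 °C to rt; MeOH quench
Reagents that add atoms: none
Why: Chemoselective borane reduction takes a free carboxylic acid much faster than a lactone, so the ring and the stereocentre should stay untouched.

Step 3
Reactants: 3 (R)-5-(hydroxymethyl)dihydrofuran-2(3H)-one
Product: 4 (R)-5-[(trityloxy)methyl]dihydrofuran-2(3H)-one
Conditions: TrCl, pyridine, rt
Reagents that add atoms: trityl chloride, ClC(c1ccccc1)(c1ccccc1)c1ccccc1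
Why: Tritylation (SN1 etherification) of the unhindered primary alcohol installs the bulky group that later shields one face of the enolate.

Step 4
Reactants: 5 veratryl alcohol (3,4-dimethoxybenzyl alcohol)
Product: 6 3,4-dimethoxybenzyl bromide
Conditions: PBr3, Et2O, 0 °C; used fresh
Reagents that add atoms: phosphorus tribromide, BrP(Br)Br
Why: PBr3 bromination of a benzylic alcohol (SN2 displacement of the phosphite ester) is the standard entry to this electron-rich bromide, which is used without storage.

Step 5
Reactants: 4 (R)-5-[(trityloxy)methyl]dihydrofuran-2(3H)-one; 6 3,4-dimethoxybenzyl bromide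
Product: 8 (3S,5R)-3-(3,4-dimethoxybenzyl)-5-[(trityloxy)methyl]dihydrofuran-2(3H)-one, via lithium enolate 7 (not isolated)
Conditions: LiN(iPr)2, THF, −78 °C; then 6, −78 to −40 °C; aq. NH4Cl
Reagents that add atoms: none
Why: LiN(iPr)2 removes a C3 proton of 4 to give the planar lithium enolate 7, whose C3 attacks the benzylic carbon of 6 in an SN2 C-alkylation that forms the C3–CH2Ar bond. The closest known reaction type is the trans-selective α-alkylation of γ-butyrolactone enolates that carry a bulky 5-(trityloxymethyl) group. No ring closes in this step. The new stereocentre C3 is controlled by the C5 stereocentre inherited from D-glutamic acid: the trityloxymethyl group covers the enolate face cis to it, so the bromide should add to the opposite face and give the trans (3S,5R) lactone. The step needs facial selectivity, C- over O-alkylation and mono- over dialkylation; these are secured by the size of the trityl group, by the soft benzylic bromide with a lithium counter-ion, and by low temperature with only a slight excess of base.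

Step 6
Reactants: 8 (3S,5R)-3-(3,4-dimethoxybenzyl)-5-[(trityloxy)methyl]dihydrofuran-2(3H)-one
Product: 9 (2S,4R)-2-(3,4-dimethoxybenzyl)-5-(trityloxy)pentane-1,4-diol
Conditions: LiAlH4, THF, 0 °C; aq. NaOH work-up
Reagents that add atoms: none
Why: Hydride reduction of the lactone opens the ring to the 1,4-diol without touching the trityl ether, the aryl ethers or the benzyl-bearing stereocentre.

Step 7
Reactants: 9 (2S,4R)-2-(3,4-dimethoxybenzyl)-5-(trityloxy)pentane-1,4-diol
Product: 10 (2R,4S)-4-(3,4-dimethoxybenzyl)pentane-1,2,5-triol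
Conditions: p-TsOH·H2O (cat.), MeOH, rt
Reagents that add atoms: none
Why: Acid-catalysed trityl ether cleavage (SN1 transfer of the trityl cation to methanol) frees the primary alcohol and exposes the terminal 1,2-diol.

Step 8
Reactants: 10 (2R,4S)-4-(3,4-dimethoxybenzyl)pentane-1,2,5-triol
Product: 12 (4S)-4-(3,4-dimethoxybenzyl)tetrahydrofuran-2-ol, via hydroxy aldehyde 11 (not isolated)
Conditions: NaIO4, THF/H2O, 0 °C to rt
Reagents that add atoms: none
Why: Periodate glycol cleavage (Malaprade reaction) cuts only the vicinal diol and expels the former template carbon as formaldehyde, after which the γ-hydroxy aldehyde 11 should close spontaneously to the five-membered lactol.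

Step 9
Reactants: 12 (4S)-4-(3,4-dimethoxybenzyl)tetrahydrofuran-2-ol
Product: 13 (S)-4-(3,4-dimethoxybenzyl)dihydrofuran-2(3H)-one
Conditions: PhI(OAc)2, TEMPO (cat.), CH2Cl2, rt
Reagents that add atoms: none
Why: TEMPO-catalysed lactol-to-lactone oxidation runs under near-neutral conditions that spare the dimethoxyarene, completing the carbonyl transposition with C4 unchanged.

Step 10
Reactants: 14 5-bromovanillin (3-bromo-4-hydroxy-5-methoxybenzaldehyde)
Product: 15 4-(benzyloxy)-3-bromo-5-methoxybenzaldehyde
Conditions: BnBr, K2CO3, DMF, rt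
Reagents that add atoms: benzyl bromide, BrCc1ccccc1
Why: Williamson etherification of the acidic phenol protects it for the coupling and the enolate chemistry, and the benzyl group can be removed at the end by hydrogenolysis.

Step 11
Reactants: 15 4-(benzyloxy)-3-bromo-5-methoxybenzaldehyde; 16 vanillin
Product: 17 4-(benzyloxy)-3-(4-formyl-2-methoxyphenoxy)-5-methoxybenzaldehyde
Conditions: CuI (cat.), picolinic acid (cat.), K3PO4, DMSO, 90 °C
Reagents that add atoms: none
Why: Copper-catalysed Ullmann diaryl ether synthesis joins the phenoxide of vanillin to an aryl bromide that is activated by its formyl group and has only one ortho substituent, under conditions that tolerate aldehydes.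

Step 12
Reactants: 17 4-(benzyloxy)-3-(4-formyl-2-methoxyphenoxy)-5-methoxybenzaldehyde
Product: 18 [4-(benzyloxy)-3-[4-(hydroxymethyl)-2-methoxyphenoxy]-5-methoxyphenyl]methanol
Conditions: NaBH4, MeOH/THF, 0 °C
Reagents that add atoms: none
Why: Borohydride reduction converts both aryl aldehydes to benzylic alcohols and leaves the diaryl ether and the benzyl ether intact.

Step 13
Reactants: 18 [4-(benzyloxy)-3-[4-(hydroxymethyl)-2-methoxyphenoxy]-5-methoxyphenyl]methanol
Product: 19 2-(benzyloxy)-5-(bromomethyl)-1-[4-(bromomethyl)-2-methoxyphenoxy]-3-methoxybenzene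
Conditions: PBr3, CH2Cl2, 0 °C; used fresh
Reagents that add atoms: phosphorus tribromide, BrP(Br)Br
Why: PBr3 bromination of both benzylic alcohols (SN2 on the phosphite esters) at low temperature should give the bis-bromide without cleaving the benzyl ether.

Step 14
Reactants: 13 (S)-4-(3,4-dimethoxybenzyl)dihydrofuran-2(3H)-one (two molecules); 19 2-(benzyloxy)-5-(bromomethyl)-1-[4-(bromomethyl)-2-methoxyphenoxy]-3-methoxybenzene
Product: 23 (3S,4S)-3-[4-[2-(benzyloxy)-5-[[(3S,4S)-4-(3,4-dimethoxybenzyl)-2-oxotetrahydrofuran-3-yl]methyl]-3-methoxyphenoxy]-3-methoxybenzyl]-4-(3,4-dimethoxybenzyl)dihydrofuran-2(3H)-one, via lithium enolate 20 (not isolated), via ring A monoalkylated bromide 21 (not isolated), via ring B monoalkylated bromide 22 (not isolated)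
Conditions: 13 (2.3 equiv), LiN(iPr)2, THF, −78 °C; then 19 (1 equiv), DMPU, −78 to −20 °C
Reagents that add atoms: none
Why: Twofold SN2 C-alkylation of the lithium enolate 20 by the two benzylic bromides, in which the C4 dimethoxybenzyl group blocks the cis face of each β-substituted butyrolactone enolate, should set each new C3 centre trans (3S,4S) by 1,2-induction as in dibenzylbutyrolactone lignan synthesis.

Step 15
Reactants: 23 O-benzyl bis-lactone from step 14
Product: 24 (3S,4S)-4-(3,4-dimethoxybenzyl)-3-[4-[5-[[(3S,4S)-4-(3,4-dimethoxybenzyl)-2-oxotetrahydrofuran-3-yl]methyl]-2-hydroxy-3-methoxyphenoxy]-3-methoxybenzyl]dihydrofuran-2(3H)-one (CNP0183104.1)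
Conditions: H2 (1 atm), Pd/C, EtOAc/EtOH, rt
Reagents that add atoms: none
Why: Catalytic hydrogenolysis cleaves the O-benzyl ether to the free phenol while the lactones, diaryl ether and methyl ethers are inert and no stereocentre is touched.

**Compound list**

1 | D-glutamic acid | N[C@H](CCC(=O)O)C(=O)O | starting material
2 | (R)-5-oxotetrahydrofuran-2-carboxylic acid | O=C1CC[C@H](C(=O)O)O1 | intermediate
3 | (R)-5-(hydroxymethyl)dihydrofuran-2(3H)-one | O=C1CC[C@H](CO)O1 | intermediate
4 | (R)-5-[(trityloxy)methyl]dihydrofuran-2(3H)-one | O=C1CC[C@H](COC(c2ccccc2)(c2ccccc2)c2ccccc2)O1 | intermediate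
5 | veratryl alcohol (3,4-dimethoxybenzyl alcohol) | COc1ccc(CO)cc1OC | starting material
6 | 3,4-dimethoxybenzyl bromide | COc1ccc(CBr)cc1OC | intermediate
7 | lithium enolate of 4 (not isolated) | [Li]OC1=CC[C@H](COC(c2ccccc2)(c2ccccc2)c2ccccc2)O1 | intermediate
8 | (3S,5R)-3-(3,4-dimethoxybenzyl)-5-[(trityloxy)methyl]dihydrofuran-2(3H)-one | O=C1[C@@H](Cc2ccc(OC)c(OC)c2)C[C@H](COC(c2ccccc2)(c2ccccc2)c2ccccc2)O1 | intermediate
9 | (2S,4R)-2-(3,4-dimethoxybenzyl)-5-(trityloxy)pentane-1,4-diol | OC[C@@H](Cc1ccc(OC)c(OC)c1)C[C@@H](O)COC(c1ccccc1)(c1ccccc1)c1ccccc1 | intermediate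
10 | (2R,4S)-4-(3,4-dimethoxybenzyl)pentane-1,2,5-triol | OC[C@@H](Cc1ccc(OC)c(OC)c1)C[C@@H](O)CO | intermediate
11 | (3S)-3-(3,4-dimethoxybenzyl)-4-hydroxybutanal (not isolated) | O=CC[C@H](Cc1ccc(OC)c(OC)c1)CO | intermediate
12 | (4S)-4-(3,4-dimethoxybenzyl)tetrahydrofuran-2-ol, both anomers | OC1C[C@H](Cc2ccc(OC)c(OC)c2)CO1 | intermediate
13 | (S)-4-(3,4-dimethoxybenzyl)dihydrofuran-2(3H)-one | O=C1C[C@H](Cc2ccc(OC)c(OC)c2)CO1 | intermediate
14 | 5-bromovanillin (3-bromo-4-hydroxy-5-methoxybenzaldehyde) | COc1cc(C=O)cc(Br)c1O | starting material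
15 | 4-(benzyloxy)-3-bromo-5-methoxybenzaldehyde | COc1cc(C=O)cc(Br)c1OCc1ccccc1 | intermediate
16 | vanillin | COc1cc(C=O)ccc1O | starting material
17 | 4-(benzyloxy)-3-(4-formyl-2-methoxyphenoxy)-5-methoxybenzaldehyde | COc1cc(C=O)ccc1Oc1cc(C=O)cc(OC)c1OCc1ccccc1 | intermediate
18 | [4-(benzyloxy)-3-[4-(hydroxymethyl)-2-methoxyphenoxy]-5-methoxyphenyl]methanol | COc1cc(CO)ccc1Oc1cc(CO)cc(OC)c1OCc1ccccc1 | intermediate
19 | 2-(benzyloxy)-5-(bromomethyl)-1-[4-(bromomethyl)-2-methoxyphenoxy]-3-methoxybenzene | COc1cc(CBr)ccc1Oc1cc(CBr)cc(OC)c1OCc1ccccc1 | intermediate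
20 | lithium enolate of 13 (not isolated) | [Li]OC1=C[C@H](Cc2ccc(OC)c(OC)c2)CO1 | intermediate
21 | (3S,4S)-3-[4-[2-(benzyloxy)-5-(bromomethyl)-3-methoxyphenoxy]-3-methoxybenzyl]-4-(3,4-dimethoxybenzyl)dihydrofuran-2(3H)-one (not isolated) | COc1ccc(C[C@@H]2COC(=O)[C@H]2Cc2ccc(Oc3cc(CBr)cc(OC)c3OCc3ccccc3)c(OC)c2)cc1OC | intermediate
22 | (3S,4S)-3-[4-(benzyloxy)-3-[4-(bromomethyl)-2-methoxyphenoxy]-5-methoxybenzyl]-4-(3,4-dimethoxybenzyl)dihydrofuran-2(3H)-one (not isolated) | BrCc1ccc(Oc2cc(C[C@@H]3C(=O)OC[C@H]3Cc3ccc(OC)c(OC)c3)cc(OC)c2OCc2ccccc2)c(OC)c1 | intermediate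
23 | (3S,4S)-3-[4-[2-(benzyloxy)-5-[[(3S,4S)-4-(3,4-dimethoxybenzyl)-2-oxotetrahydrofuran-3-yl]methyl]-3-methoxyphenoxy]-3-methoxybenzyl]-4-(3,4-dimethoxybenzyl)dihydrofuran-2(3H)-one | COc1ccc(C[C@@H]2COC(=O)[C@H]2Cc2ccc(Oc3cc(C[C@@H]4C(=O)OC[C@H]4Cc4ccc(OC)c(OC)c4)cc(OC)c3OCc3ccccc3)c(OC)c2)cc1OC | intermediate
24 | (3S,4S)-4-(3,4-dimethoxybenzyl)-3-[4-[5-[[(3S,4S)-4-(3,4-dimethoxybenzyl)-2-oxotetrahydrofuran-3-yl]methyl]-2-hydroxy-3-methoxyphenoxy]-3-methoxybenzyl]dihydrofuran-2(3H)-one (CNP0183104.1) | COc1ccc(C[C@@H]2COC(=O)[C@H]2Cc2ccc(Oc3cc(C[C@@H]4C(=O)OC[C@H]4Cc4ccc(OC)c(OC)c4)cc(OC)c3O)c(OC)c2)cc1OC | target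

**Count and risks**

Total step count: 15. Longest linear sequence: 10 steps (steps 1, 2, 3, 5, 6, 7, 8, 9, 14, 15).

Steps most likely to fail:

1. Step 14. The second alkylation may stall, proton transfer between the monoalkylated lactone and remaining enolate may cause over-alkylation and erode the trans ratio, and the electron-rich bis-bromide may consume itself by self-alkylation. The fallback replaces alkylation by aldol addition and reductive removal of the carbinol oxygen. It sets out from 13 and 17. Enolate 20 (LiN(iPr)2, THF, −78 °C) is added to both formyl groups of 17 to give the bis(benzylic alcohol) aldol adduct F1, trans at each lactone and a mixture of carbinol epimers. Hydrogenolysis (H2, Pd/C, AcOH, cat. HClO4) should then remove both benzylic hydroxyl groups together with the O-benzyl group. The fallback comes back to the route at 24, and steps 12, 13 and 15 are no longer needed.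

2. Step 11. Turnover at copper may be slow with an electron-poor phenoxide and an ortho-alkoxy aryl bromide, so that reductive loss of bromine and base-driven side reactions of the aldehydes compete. The fallback reverses the polarity of the C–O bond formation to a nucleophilic aromatic substitution. It sets out from 14. Copper-mediated hydroxylation (aq. NaOH, Cu powder, reflux) gives 3,4-dihydroxy-5-methoxybenzaldehyde F2. Benzylation at the more acidic hydroxyl para to the formyl group (BnBr, Li2CO3, DMF) gives 4-(benzyloxy)-3-hydroxy-5-methoxybenzaldehyde F3. Its phenoxide displaces fluoride from purchased 4-fluoro-3-methoxybenzaldehyde (COc1cc(C=O)ccc1F; K2CO3, DMF, 120 °C), where the para formyl group activates the ring. The fallback comes back to the route at 17.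

3. Step 5. Proton exchange between product 8 and enolate 7 may lead to dialkylation at C3 and to loss of trans selectivity, and bromide 6 may self-condense before it is consumed. The fallback keeps the enolate benzylation by 6 but moves stereocontrol to an oxazolidinone auxiliary. It sets out from 6. (S)-4-Benzyl-3-[4-(tert-butoxy)-4-oxobutanoyl]oxazolidin-2-one F4 is made from mono-tert-butyl succinate and (S)-4-benzyloxazolidin-2-one through the pivaloyl mixed anhydride. It is deprotonated (NaN(SiMe3)2, THF, −78 °C) and benzylated by 6 on the face away from the ring benzyl group to give (S)-4-benzyl-3-[(2S)-4-(tert-butoxy)-2-(3,4-dimethoxybenzyl)-4-oxobutanoyl]oxazolidin-2-one F5. LiBH4 (THF/H2O, 0 °C) removes the auxiliary reductively to give tert-butyl (3S)-3-(3,4-dimethoxybenzyl)-4-hydroxybutanoate F6. CF3CO2H in CH2Cl2 lactonises F6. The fallback comes back to the route at 13, and steps 1 to 3 and 6 to 9 are no longer needed.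

Further compounds
F1 | step 14 | bis(benzylic alcohol) from twofold aldol addition of 20 to 17 (trans lactones, carbinol epimers) | COc1ccc(C[C@@H]2COC(=O)[C@H]2C(O)c2ccc(Oc3cc(C(O)[C@@H]4C(=O)OC[C@H]4Cc4ccc(OC)c(OC)c4)cc(OC)c3OCc3ccccc3)c(OC)c2)cc1OC
F2 | step 11 | 3,4-dihydroxy-5-methoxybenzaldehyde | COc1cc(C=O)cc(O)c1O
F3 | step 11 | 4-(benzyloxy)-3-hydroxy-5-methoxybenzaldehyde | COc1cc(C=O)cc(O)c1OCc1ccccc1
F4 | step 5 | (S)-4-benzyl-3-[4-(tert-butoxy)-4-oxobutanoyl]oxazolidin-2-one | CC(C)(C)OC(=O)CCC(=O)N1[C@@H](Cc2ccccc2)COC1=O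
F5 | step 5 | (S)-4-benzyl-3-[(2S)-4-(tert-butoxy)-2-(3,4-dimethoxybenzyl)-4-oxobutanoyl]oxazolidin-2-one | CC(C)(C)OC(=O)C[C@H](Cc1ccc(OC)c(OC)c1)C(=O)N1[C@@H](Cc2ccccc2)COC1=O
F6 | step 5 | tert-butyl (3S)-3-(3,4-dimethoxybenzyl)-4-hydroxybutanoate | CC(C)(C)OC(=O)C[C@H](Cc1ccc(OC)c(OC)c1)CO
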